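(All runs are calculated with constants of no real substance; the scatter is artificial.)

If substrate falls pseudo-first-order while reagent stays at a held level, count n lifetimes: a closed flask then keeps exp(−n) of its substrate and a tank keeps 1/(1+n).

| flask | substrate | reagent | remark | time |
|---|---|---|---|---|
| blue | 0.050 M | 0.125 M | run made earlier |  |
| grey | 0.050 M | 0.062 M | run made earlier |  |
| violet | 0.050 M | 0.25 M | run made earlier |  |
| ash | 0.050 M | 0.125 M | one stirred flow tank at steady state, fed with the mixture as stated, mean residence time 7.50 min |  |
| birch | 0.050 M (fed, over 2.00 min) | 0.125 M | a stirred flask in which substrate is dosed at a steady rate over 2.00 min without added volume, worked up at 2.5 min | 2.5 min |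
| cedar | 0.050 M | 0.125 M | one stirred flow tank at steady state, fed with the mixture as stated, mean residence time 2.5 min |  |
| elm | 0.050 M | 0.125 M | everything together in a closed stirred flask, run for 2.5 min | 2.5 min |

- blue (time / min: product / %, substrate / %): 0.500: 4.4, 61.9; 1.00: 20.2, 42.1; 1.50: 36.1, 29.8; 2.00: 47.6, 22.7; 2.50: 57.1, 17.3
- grey (time / s: product / %, substrate / %): 10.0: 0.1, 91.6; 25.0: 0.3, 82.0; 40.0: 2.9, 74.4; 60.0: 6.9, 65.0; 90.0: 13.1, 55.1
- violet (time / s: product / %, substrate / %): 10.0: 1.6, 70.9; 25.0: 11.0, 44.4; 40.0: 27.0, 28.3; 60.0: 48.1, 16.8; 90.0: 70.7, 8.3

(readings scatter by 0.5 percentage points)

- the stated concentrations are those of everything mixed, before any reaction; amounts are the same in each set-up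
- the feed brings no volume worth counting
- the earlier runs were made in a closed, stirred flask

* the set-up with the highest amount of product at the outlet or at the end, in percent of the substrate put in ("none" if the first two lie within 2 percentage points) (ash / birch / cedar / elm / none)
* amount of product at the outlet or at the end, in percent of the substrate put in, ash
* amount of product at the outlet or at the end, in percent of the substrate put in, birch
* amount of product at the outlet or at the end, in percent of the substrate put in, cedar
* amount of product at the outlet or at the end, in percent of the substrate put in, elm

Read the lifetime of substrate at the reagent charge of elm, the time for a fall to 1/e with reagent held at that charge, 0.969 min, from the first violet reading. Read it again from the first grey reading, which gives 0.942 min. These runs differ in reagent by a factor of 4.03, so trust the lifetime.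

Now reach the substrate in elm by two ways. Elm repeats blue, which reads 17.3% at 2.50 min. The count gives 2.58 lifetimes and 7.58%. The count cheats, since the blue reading is worth 1.75 lifetimes, a mean reagent share of 68.0%. Charge one reagent per substrate lost and one more per product: blue ends at a share of 44.1%, and the midpoint between that and the start is 72.0%, near the share needed.

Give ash that end share as my own assumption: 3.41 lifetimes leave 22.7% substrate, more than the 17.3% in blue. But blue still lacks 25.6% between substrate lost and product, and ash has 3.00 times the time to close it, so I put ash above the 57.1% of elm. Birch substrate arrives on average at mid-dose and stays 1.50 min, where blue reads 36.1% of product.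

The forecast says ash, with birch at 32% and elm at 57.1%, and with ash at 62% and cedar at 40%, “assuming the lag barely matters in a tank”.

The flasks put ash first: ash 63.4%, elm 57.1%, cedar 39.5%, birch 34.8%.

    substrate + reagent → intermediate A (k = 0.140 M⁻¹ s⁻¹)
    intermediate A → intermediate B (k = 0.0580 s⁻¹)
    reagent + intermediate B → product (k = 0.230 M⁻¹ s⁻¹)

Ash holds reagent at 43.7% of its charge, and beside the product stand 2.86% of intermediate A and 11.2% of intermediate B, which leaves 22.5% for substrate. The lifetime at that share counts 3.38 lifetimes in ash and gives 22.8% substrate. A neighbour of elm with 0.020 M of substrate ends with 75% of its reagent, so the midpoint between that share and its start counts 2.25 lifetimes and gives 10.5% substrate, and that flask holds 11% of its charged substrate.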